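**Plan** (cyclohexane carbons are C1'–C6', C1' being bonded to C2 of the dihydrobenzofuran)

- Cuts, in order: the aryl C7a–O1 bond (intramolecular aryl etherification); the C2–C3 bond (auxiliary-controlled aldol of an arylacetyl imide with a cyclohexane carbaldehyde); the C3'–O and C4'–OMe bonds back to a cyclohex-3-enol; last, the cyclohexene itself is traced to a cyclopentane carrying a fused cyclopropane.
- Enabling feature: the tertiary carbinol C1' (flanked by two CH2) and the trans-diaxial C3'-OH/C4'-OMe pair read as a homoallylic alcohol C1'(O)–C2'H2–C3'=C4'. That is the product of a cyclopropylcarbinyl-to-homoallyl opening in which C2' was a cyclopropane CH2, C1'–C3' the fusion bond of a bicyclo[3.1.0]hexane and C4' a carbinol.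
- Forward: cyclopentenone 1 → allylic alcohol → bicyclo[3.1.0]hexanol → ring expansion to the cyclohexenol (step 5) → epoxide, methanolysis, acetonide, aldehyde 12. The aryl piece 21 comes from a dihydroferulate by Claisen rearrangement; union is by aldol; the dihydrobenzofuran ring is closed last by C–O coupling, then deprotection.
- Stereochemistry: a CBS reduction sets one carbinol, which steers the cyclopropanation. The cyclopropane configuration is relayed to C1' by invertive ester participation in the ring expansion (the CBS carbinol is erased). C1'-OH directs the epoxidation and trans-diaxial opening sets C3'/C4'. The Evans auxiliary sets C2/C3, and the etherification retains C2.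

Key step: step 5

Remark: the (S)-oxazaborolidine is assumed to give the R alcohol 2 (alkene arm acting as the large group); if the sense were reversed the (R)-catalyst would be used.

Step 1
Reactants: 1 methyl 3-oxocyclopent-1-ene-1-carboxylate
Product: 2 methyl (R)-3-hydroxycyclopent-1-ene-1-carboxylate
Conditions: (S)-1-methyl-3,3-diphenyltetrahydro-1H,3H-pyrrolo[1,2-c][1,3,2]oxazaborole (10 mol %), BH3·SMe2, THF, −20 °C; MeOH quench, aqueous work-up
Reagents that add atoms: none
Why: Corey–Bakshi–Shibata reduction, in which the catalyst-bound borane should deliver hydride to one face of the ketone (enoate arm as the large group) and so set the R carbinol by catalyst control while the ester and the electron-poor alkene stay untouched.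

Step 2
Reactants: 2 methyl (R)-3-hydroxycyclopent-1-ene-1-carboxylate
Product: 3 (R)-3-(hydroxymethyl)cyclopent-2-en-1-ol
Conditions: i-Bu2AlH (3.5 equiv), CH2Cl2, −78 → 0 °C; aq potassium sodium tartrate
Reagents that add atoms: none
Why: 1,2-reduction of the α,β-unsaturated ester by the aluminium hydride should give the allylic primary alcohol without touching the carbinol stereocentre.

Step 3
Reactants: 3 (R)-3-(hydroxymethyl)cyclopent-2-en-1-ol
Product: 4 (1S,2R,5S)-5-(hydroxymethyl)bicyclo[3.1.0]hexan-2-ol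
Conditions: Et2Zn (4 equiv), CH2I2 (4 equiv), CH2Cl2, −10 °C → rt; aq NH4Cl
Reagents that add atoms: diiodomethane, ICI
Why: Simmons–Smith cyclopropanation (Furukawa variant), in which the zinc alkoxide of the ring carbinol delivers the methylene to the alkene face syn to it and so sets both bridgehead carbons cis to the hydroxyl.

Step 4
Reactants: 4 (1S,2R,5S)-5-(hydroxymethyl)bicyclo[3.1.0]hexan-2-ol
Product: 5 [(1S,4R,5S)-4-hydroxybicyclo[3.1.0]hexan-1-yl]methyl 4-methoxybenzoate
Conditions: 4-methoxybenzoyl chloride (1.05 equiv), 2,4,6-collidine, CH2Cl2, −40 °C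
Reagents that add atoms: 4-methoxybenzoyl chloride, COc1ccc(cc1)C(Cl)=O
Why: Chemoselective nucleophilic acyl substitution, the primary alcohol being acylated in preference to the secondary carbinol that sits on the concave face next to the cyclopropane.

Step 5
Reactants: 5 [(1S,4R,5S)-4-hydroxybicyclo[3.1.0]hexan-1-yl]methyl 4-methoxybenzoate
Product: 7 [(S)-1-hydroxycyclohex-3-en-1-yl]methyl 4-methoxybenzoate, via spiro dioxolan-2-ylium ion 6 (not isolated)
Conditions: TsOH·H2O (10 mol %), 1,4-dioxane/H2O (9:1), 40 °C; aq NaHCO3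
Reagents that add atoms: water, O
Why: Mild acid ionizes the secondary cyclopropylcarbinol at C4 of the bicyclohexane; the cation opens by scission of the fusion bond C1–C5 while the carbonyl oxygen of the neighbouring ester closes on C1 from the rear, which turns the cyclopentane plus the cyclopropane CH2 (C6) into the cyclohex-3-ene ring and parks the charge in dioxolan-2-ylium ion 6, and water then opens 6 to the hydroxy ester, any tertiary ester converging on primary ester 7 through the same orthoacid. The closest known reaction type is the acid-promoted cyclopropylcarbinyl-to-homoallyl ring expansion of thujane-type bicyclo[3.1.0]hexan-2-ols (sabinene hydrate to terpinen-4-ol, likewise the i-steroid rearrangement), combined with classical acyloxy neighbouring-group participation. The six-membered carbocycle is not closed but released by cleavage of the zero-atom bridge; the only ring closed is the transient dioxolanylium ring, by a 5-exo-tet attack at C1. The one new stereocentre, the tertiary carbinol carbon, arises by inversion at cyclopropane carbon C1, so it is dictated by the cyclopropane configuration of step 3 and thus by the CBS carbinol, which is itself erased when C4 becomes sp2. The step needs scission of the fusion bond and not of the external C5–C6 bond, and capture at C1 and not return to C4: C1 is the only cyclopropane carbon that can bear the charge as a tertiary centre and the only one the ester reaches through a five-membered transition state, return to C4 is degenerate, and loss of cyclopropane strain makes 7 the sink. The acid is kept weak and aqueous so that the tertiary alcohol of 7, deactivated by its β-acyloxy group, does not re-ionize and racemize.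

Step 6
Reactants: 7 [(S)-1-hydroxycyclohex-3-en-1-yl]methyl 4-methoxybenzoate
Product: 8 [(1S,3S,6R)-3-hydroxy-7-oxabicyclo[4.1.0]heptan-3-yl]methyl 4-methoxybenzoate
Conditions: VO(acac)2 (5 mol %), t-BuOOH (1.5 equiv), CH2Cl2, rt
Reagents that add atoms: tert-butyl hydroperoxide, CC(C)(C)OO
Why: Vanadium-catalysed hydroxyl-directed epoxidation, in which the axial tertiary homoallylic hydroxyl binds the vanadium peroxide and should deliver oxygen to the alkene face syn to it, setting both epoxide carbons.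

Step 7
Reactants: 8 [(1S,3S,6R)-3-hydroxy-7-oxabicyclo[4.1.0]heptan-3-yl]methyl 4-methoxybenzoate
Product: 10 [(1S,5S,6S)-6-methoxy-3,3-dimethyl-2,4-dioxabicyclo[3.3.1]nonan-1-yl]methyl 4-methoxybenzoate, via methoxy diol 9 (not isolated)
Conditions: camphor-10-sulfonic acid (10 mol %), MeOH, rt; concentrate; 2,2-dimethoxypropane, acetone, rt
Reagents that add atoms: methanol, CO; 2,2-dimethoxypropane, COC(C)(C)OC
Why: Acid-catalysed epoxide methanolysis under the Fürst–Plattner rule should open trans-diaxially through the chair that keeps the acyloxymethyl arm equatorial (attack at the carbon remote from the C1 oxygen), placing OMe anti to the new secondary hydroxyl, and only this regioisomer has the cis-1,3-diol that the following acetalization locks as the bridged acetonide.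

Step 8
Reactants: 10 [(1S,5S,6S)-6-methoxy-3,3-dimethyl-2,4-dioxabicyclo[3.3.1]nonan-1-yl]methyl 4-methoxybenzoate
Product: 11 [(1S,5S,6S)-6-methoxy-3,3-dimethyl-2,4-dioxabicyclo[3.3.1]nonan-1-yl]methanol
Conditions: NaOMe (0.3 equiv), MeOH, 40 °C
Reagents that add atoms: none
Why: Methoxide-catalysed transesterification should remove the benzoate while the ketal and all stereocentres are inert to base.

Step 9
Reactants: 11 [(1S,5S,6S)-6-methoxy-3,3-dimethyl-2,4-dioxabicyclo[3.3.1]nonan-1-yl]methanol
Product: 12 (1S,5S,6S)-6-methoxy-3,3-dimethyl-2,4-dioxabicyclo[3.3.1]nonane-1-carbaldehyde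
Conditions: Dess–Martin periodinane (1.3 equiv), CH2Cl2, rt
Reagents that add atoms: none
Why: Dess–Martin oxidation of the neopentyl-type primary alcohol should give the aldehyde, whose α-carbon is quaternary and therefore cannot epimerize.

Step 10
Reactants: 13 methyl 3-(4-hydroxy-3-methoxyphenyl)propanoate
Product: 14 methyl 3-[3-methoxy-4-(prop-2-en-1-yloxy)phenyl]propanoate
Conditions: allyl bromide, K2CO3, acetone, reflux
Reagents that add atoms: allyl bromide, C=CCBr
Why: Williamson etherification of the phenoxide with the allylic bromide.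

Step 11
Reactants: 14 methyl 3-[3-methoxy-4-(prop-2-en-1-yloxy)phenyl]propanoate
Product: 15 methyl 3-[4-hydroxy-3-methoxy-5-(prop-2-en-1-yl)phenyl]propanoate
Conditions: N,N-diethylaniline, 200 °C
Reagents that add atoms: none
Why: Aromatic Claisen rearrangement, the [3,3] shift delivering the allyl group to the only free ortho position before rearomatization.

Step 12
Reactants: 15 methyl 3-[4-hydroxy-3-methoxy-5-(prop-2-en-1-yl)phenyl]propanoate
Product: 16 methyl 3-[3-methoxy-5-(prop-2-en-1-yl)-4-(trifluoromethanesulfonyloxy)phenyl]propanoate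
Conditions: Tf2O, pyridine, CH2Cl2, 0 °C
Reagents that add atoms: trifluoromethanesulfonic anhydride, O=S(=O)(OS(=O)(=O)C(F)(F)F)C(F)(F)F
Why: O-Sulfonylation of the phenol turns the phenolic carbon into the electrophile for the later C–O coupling and deactivates the arene towards the oxidants that follow.

Step 13
Reactants: 16 methyl 3-[3-methoxy-5-(prop-2-en-1-yl)-4-(trifluoromethanesulfonyloxy)phenyl]propanoate
Product: 19 2-[3-methoxy-5-(3-methoxy-3-oxopropyl)-2-(trifluoromethanesulfonyloxy)phenyl]acetic acid, via ozonide 17 (not isolated), via arylacetaldehyde 18 (not isolated)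
Conditions: O3, CH2Cl2, −78 °C; Me2S, −78 °C → rt; then NaClO2, NaH2PO4, 2-methylbut-2-ene, t-BuOH/H2O, rt
Reagents that add atoms: ozone, [O-][O+]=O; sodium chlorite, [Na+].[O-]Cl=O
Why: Ozonolysis of the terminal alkene (far faster than attack on the triflate-deactivated arene) followed by Pinnick oxidation of the sensitive arylacetaldehyde without isolation should give the arylacetic acid.

Step 14
Reactants: 19 2-[3-methoxy-5-(3-methoxy-3-oxopropyl)-2-(trifluoromethanesulfonyloxy)phenyl]acetic acid
Product: 21 methyl 3-[3-[2-[(S)-4-benzyl-2-oxo-1,3-oxazolidin-3-yl]-2-oxoethyl]-5-methoxy-4-(trifluoromethanesulfonyloxy)phenyl]propanoate, via mixed pivalic anhydride 20 (not isolated)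
Conditions: PivCl, Et3N, THF, −20 °C; then lithium salt of (S)-4-benzyl-1,3-oxazolidin-2-one (from n-BuLi, THF, −78 °C), −78 → 0 °C; 1 M HCl work-up
Reagents that add atoms: (S)-4-benzyl-1,3-oxazolidin-2-one, O=C1N[C@@H](Cc2ccccc2)CO1
Why: N-Acylation of the lithiated oxazolidinone by the mixed anhydride, which is attacked at its less hindered arylacetyl carbonyl.

Step 15
Reactants: 21 methyl 3-[3-[2-[(S)-4-benzyl-2-oxo-1,3-oxazolidin-3-yl]-2-oxoethyl]-5-methoxy-4-(trifluoromethanesulfonyloxy)phenyl]propanoate; 12 (1S,5S,6S)-6-methoxy-3,3-dimethyl-2,4-dioxabicyclo[3.3.1]nonane-1-carbaldehyde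
Product: 24 methyl 3-[3-[(2S,3S)-1-[(S)-4-benzyl-2-oxo-1,3-oxazolidin-3-yl]-3-hydroxy-3-[(1S,5S,6S)-6-methoxy-3,3-dimethyl-2,4-dioxabicyclo[3.3.1]nonan-1-yl]-1-oxopropan-2-yl]-5-methoxy-4-(trifluoromethanesulfonyloxy)phenyl]propanoate, via Z boron enolate 22 (not isolated), via boron aldolate 23 (not isolated)
Conditions: Bu2BOTf (1.2 equiv), i-Pr2NEt (1.4 equiv), CH2Cl2, −78 → 0 °C; 12, −78 → 0 °C; pH 7 buffer, MeOH, 30% H2O2, 0 °C
Reagents that add atoms: none
Why: Evans syn aldol, in which the Z boron enolate adds through a chair Zimmerman–Traxler transition state with the auxiliary dipole opposed, so that both new stereocentres (the future C3 and C2 of the dihydrobenzofuran) are set by the auxiliary and the weak facial bias of the quaternary α-oxygenated aldehyde is overridden.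

Step 16
Reactants: 24 methyl 3-[3-[(2S,3S)-1-[(S)-4-benzyl-2-oxo-1,3-oxazolidin-3-yl]-3-hydroxy-3-[(1S,5S,6S)-6-methoxy-3,3-dimethyl-2,4-dioxabicyclo[3.3.1]nonan-1-yl]-1-oxopropan-2-yl]-5-methoxy-4-(trifluoromethanesulfonyloxy)phenyl]propanoate
Product: 25 2-[(1S,2R)-1,3-dihydroxy-1-[(1S,5S,6S)-6-methoxy-3,3-dimethyl-2,4-dioxabicyclo[3.3.1]nonan-1-yl]propan-2-yl]-4-(3-hydroxypropyl)-6-methoxyphenyl trifluoromethanesulfonate
Conditions: LiBH4 (4 equiv), MeOH (4 equiv), THF, 0 °C → rt
Reagents that add atoms: none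
Why: Borohydride reduction should cleave the exocyclic imide carbonyl to the primary alcohol (releasing the auxiliary) and reduce the side-chain methyl ester, while the aryl triflate, the ketal and the stereocentres are inert.

Step 17
Reactants: 25 2-[(1S,2R)-1,3-dihydroxy-1-[(1S,5S,6S)-6-methoxy-3,3-dimethyl-2,4-dioxabicyclo[3.3.1]nonan-1-yl]propan-2-yl]-4-(3-hydroxypropyl)-6-methoxyphenyl trifluoromethanesulfonate
Product: 26 3-[(2S,3R)-3-(hydroxymethyl)-7-methoxy-2-[(1S,5S,6S)-6-methoxy-3,3-dimethyl-2,4-dioxabicyclo[3.3.1]nonan-1-yl]-2,3-dihydro-1-benzofuran-5-yl]propan-1-ol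
Conditions: Pd(OAc)2 (5 mol %), 2-di-tert-butylphosphino-2',4',6'-triisopropylbiphenyl (7 mol %), Cs2CO3 (1.5 equiv), toluene (0.02 M), 80 °C
Reagents that add atoms: none
Why: Intramolecular Buchwald–Hartwig etherification, in which zerovalent palladium inserts into the aryl triflate and C–O reductive elimination from the secondary alkoxide (the only oxygen that can form a five-membered ring, the tertiary one being masked in the ketal) closes the dihydrobenzofuran with retention at the carbinol carbon, so the syn aldol pair becomes the 2,3-trans pair.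

Step 18
Reactants: 26 3-[(2S,3R)-3-(hydroxymethyl)-7-methoxy-2-[(1S,5S,6S)-6-methoxy-3,3-dimethyl-2,4-dioxabicyclo[3.3.1]nonan-1-yl]-2,3-dihydro-1-benzofuran-5-yl]propan-1-ol
Product: 27 (1S,3S,4S)-1-[(2S,3R)-3-(hydroxymethyl)-5-(3-hydroxypropyl)-7-methoxy-2,3-dihydro-1-benzofuran-2-yl]-4-methoxycyclohexane-1,3-diol
Conditions: AcOH/H2O/THF (3:1:1), 45 °C
Reagents that add atoms: none
Why: Acid-catalysed ketal hydrolysis should release the cis-1,3-diol without affecting the aryl ether, the methyl ether or any stereocentre.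

**Compound list**

1 | methyl 3-oxocyclopent-1-ene-1-carboxylate | COC(=O)C1=CC(=O)CC1 | starting material
2 | methyl (R)-3-hydroxycyclopent-1-ene-1-carboxylate | COC(=O)C1=C[C@H](O)CC1 | intermediate
3 | (R)-3-(hydroxymethyl)cyclopent-2-en-1-ol | OCC1=C[C@H](O)CC1 | intermediate
4 | (1S,2R,5S)-5-(hydroxymethyl)bicyclo[3.1.0]hexan-2-ol | OC[C@@]12C[C@@H]1[C@H](O)CC2 | intermediate
5 | [(1S,4R,5S)-4-hydroxybicyclo[3.1.0]hexan-1-yl]methyl 4-methoxybenzoate | COc1ccc(cc1)C(=O)OC[C@@]12C[C@@H]1[C@H](O)CC2 | intermediate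
6 | (5S)-2-(4-methoxyphenyl)-1,3-dioxaspiro[4.5]dec-7-en-2-ylium | COc1ccc(cc1)C1=[O+]C[C@]2(O1)CCC=CC2 | intermediate
7 | [(S)-1-hydroxycyclohex-3-en-1-yl]methyl 4-methoxybenzoate | COc1ccc(cc1)C(=O)OC[C@]1(O)CCC=CC1 | intermediate
8 | [(1S,3S,6R)-3-hydroxy-7-oxabicyclo[4.1.0]heptan-3-yl]methyl 4-methoxybenzoate | COc1ccc(cc1)C(=O)OC[C@]1(O)CC[C@H]2O[C@H]2C1 | intermediate
9 | [(1S,3S,4S)-1,3-dihydroxy-4-methoxycyclohexyl]methyl 4-methoxybenzoate | COc1ccc(cc1)C(=O)OC[C@]1(O)CC[C@H](OC)[C@@H](O)C1 | intermediate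
10 | [(1S,5S,6S)-6-methoxy-3,3-dimethyl-2,4-dioxabicyclo[3.3.1]nonan-1-yl]methyl 4-methoxybenzoate | COc1ccc(cc1)C(=O)OC[C@]1(OC2(C)C)CC[C@H](OC)[C@@H](O2)C1 | intermediate
11 | [(1S,5S,6S)-6-methoxy-3,3-dimethyl-2,4-dioxabicyclo[3.3.1]nonan-1-yl]methanol | OC[C@]1(OC2(C)C)CC[C@H](OC)[C@@H](O2)C1 | intermediate
12 | (1S,5S,6S)-6-methoxy-3,3-dimethyl-2,4-dioxabicyclo[3.3.1]nonane-1-carbaldehyde | O=C[C@]1(OC2(C)C)CC[C@H](OC)[C@@H](O2)C1 | intermediate
13 | methyl 3-(4-hydroxy-3-methoxyphenyl)propanoate | COC(=O)CCc1ccc(O)c(OC)c1 | starting material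
14 | methyl 3-[3-methoxy-4-(prop-2-en-1-yloxy)phenyl]propanoate | COC(=O)CCc1ccc(OCC=C)c(OC)c1 | intermediate
15 | methyl 3-[4-hydroxy-3-methoxy-5-(prop-2-en-1-yl)phenyl]propanoate | COC(=O)CCc1cc(CC=C)c(O)c(OC)c1 | intermediate
16 | methyl 3-[3-methoxy-5-(prop-2-en-1-yl)-4-(trifluoromethanesulfonyloxy)phenyl]propanoate | COC(=O)CCc1cc(CC=C)c(OS(=O)(=O)C(F)(F)F)c(OC)c1 | intermediate
17 | methyl 3-[3-methoxy-5-(1,2,4-trioxolan-3-ylmethyl)-4-(trifluoromethanesulfonyloxy)phenyl]propanoate | COC(=O)CCc1cc(CC2OCOO2)c(OS(=O)(=O)C(F)(F)F)c(OC)c1 | intermediate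
18 | methyl 3-[3-methoxy-5-(2-oxoethyl)-4-(trifluoromethanesulfonyloxy)phenyl]propanoate | COC(=O)CCc1cc(CC=O)c(OS(=O)(=O)C(F)(F)F)c(OC)c1 | intermediate
19 | 2-[3-methoxy-5-(3-methoxy-3-oxopropyl)-2-(trifluoromethanesulfonyloxy)phenyl]acetic acid | COC(=O)CCc1cc(CC(O)=O)c(OS(=O)(=O)C(F)(F)F)c(OC)c1 | intermediate
20 | 2-[3-methoxy-5-(3-methoxy-3-oxopropyl)-2-(trifluoromethanesulfonyloxy)phenyl]acetic pivalic anhydride | COC(=O)CCc1cc(CC(=O)OC(=O)C(C)(C)C)c(OS(=O)(=O)C(F)(F)F)c(OC)c1 | intermediate
21 | methyl 3-[3-[2-[(S)-4-benzyl-2-oxo-1,3-oxazolidin-3-yl]-2-oxoethyl]-5-methoxy-4-(trifluoromethanesulfonyloxy)phenyl]propanoate | COC(=O)CCc1cc(CC(=O)N2[C@@H](Cc3ccccc3)COC2=O)c(OS(=O)(=O)C(F)(F)F)c(OC)c1 | intermediate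
22 | (Z)-dibutylboron enolate of 21 (O-bound boron, aryl cis to OB) | CCCCB(CCCC)O/C(=C\c1cc(CCC(=O)OC)cc(OC)c1OS(=O)(=O)C(F)(F)F)N1[C@@H](Cc2ccccc2)COC1=O | intermediate
23 | O-dibutylboryl derivative of aldol 24 | O=C1OC[C@H](Cc2ccccc2)N1C(=O)[C@@H](c3cc(CCC(=O)OC)cc(OC)c3OS(=O)(=O)C(F)(F)F)[C@H](OB(CCCC)CCCC)[C@]4(OC5(C)C)CC[C@H](OC)[C@@H](O5)C4 | intermediate
24 | methyl 3-[3-[(2S,3S)-1-[(S)-4-benzyl-2-oxo-1,3-oxazolidin-3-yl]-3-hydroxy-3-[(1S,5S,6S)-6-methoxy-3,3-dimethyl-2,4-dioxabicyclo[3.3.1]nonan-1-yl]-1-oxopropan-2-yl]-5-methoxy-4-(trifluoromethanesulfonyloxy)phenyl]propanoate | O=C1OC[C@H](Cc2ccccc2)N1C(=O)[C@@H](c3cc(CCC(=O)OC)cc(OC)c3OS(=O)(=O)C(F)(F)F)[C@H](O)[C@]4(OC5(C)C)CC[C@H](OC)[C@@H](O5)C4 | intermediate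
25 | 2-[(1S,2R)-1,3-dihydroxy-1-[(1S,5S,6S)-6-methoxy-3,3-dimethyl-2,4-dioxabicyclo[3.3.1]nonan-1-yl]propan-2-yl]-4-(3-hydroxypropyl)-6-methoxyphenyl trifluoromethanesulfonate | OCCCc1cc([C@H](CO)[C@H](O)[C@]2(OC3(C)C)CC[C@H](OC)[C@@H](O3)C2)c(OS(=O)(=O)C(F)(F)F)c(OC)c1 | intermediate
26 | 3-[(2S,3R)-3-(hydroxymethyl)-7-methoxy-2-[(1S,5S,6S)-6-methoxy-3,3-dimethyl-2,4-dioxabicyclo[3.3.1]nonan-1-yl]-2,3-dihydro-1-benzofuran-5-yl]propan-1-ol | COc1cc(CCCO)cc2c1O[C@H]([C@]1(OC3(C)C)CC[C@H](OC)[C@@H](O3)C1)[C@H]2CO | intermediate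
27 | (1S,3S,4S)-1-[(2S,3R)-3-(hydroxymethyl)-5-(3-hydroxypropyl)-7-methoxy-2,3-dihydro-1-benzofuran-2-yl]-4-methoxycyclohexane-1,3-diol | COc1cc(CCCO)cc2c1O[C@H]([C@]1(O)CC[C@H](OC)[C@@H](O)C1)[C@H]2CO | target

**Totals**

Total step count: 18. Longest linear sequence: 13 steps (steps 1–9, then 15–18); steps 10–14 form the convergent aryl branch.

**Three steps most likely to fail**

1. Step 5. What may go wrong: the ester may close on the cyclopropane CH2 through a six-membered acyloxonium (scission of the external bond, which is better aligned with the cationic p orbital); ionization may stall because the acyloxymethyl group deactivates C1; or a free homoallyl cation, or re-ionization of the tertiary alcohol, may erode the enantiomeric purity. Fallback (a different ring construction): it does not branch from an intermediate of the route; it replaces 1 to 6, starts from commercial 2-bromoacrolein and buta-1,3-diene, and comes back at 7. An enantioselective Diels–Alder reaction under the oxazaborolidinone made from N-tosyltryptophan and butylboronic acid (CH2Cl2, −78 °C, catalyst enantiomer chosen for the R adduct) should give (R)-1-bromocyclohex-3-ene-1-carbaldehyde F1. NaBH4 in MeOH then gives [(R)-1-bromocyclohex-3-en-1-yl]methanol F2. K2CO3 in MeOH closes (S)-1-oxaspiro[2.5]oct-5-ene F3 by intramolecular SN2 with inversion at the quaternary carbon. 4-Methoxybenzoic acid with Cs2CO3 in DMF at 80 °C opens F3 at its CH2 terminus and gives 7.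

2. Step 17. What may go wrong: sulfur–oxygen cleavage of the triflate by carbonate or alkoxide, β-hydride elimination from the palladium alkoxide, or intermolecular etherification by the two primary alcohols. Fallback (oxidative copper coupling in place of palladium cross-coupling): it sets out from 25 and comes back at 26. Miyaura borylation of the aryl triflate (Pd(dppf)Cl2, bis(pinacolato)diboron, KOAc, dioxane, 80 °C) should give 3-[3-[(1S,2R)-1,3-dihydroxy-1-[(1S,5S,6S)-6-methoxy-3,3-dimethyl-2,4-dioxabicyclo[3.3.1]nonan-1-yl]propan-2-yl]-5-methoxy-4-(4,4,5,5-tetramethyl-1,3,2-dioxaborolan-2-yl)phenyl]propan-1-ol F4. An intramolecular Chan–Lam etherification (Cu(OAc)2, pyridine, 4 Å sieves, air, CH2Cl2, rt) should then close the five-membered ring with retention at the carbinol carbon to give 26.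

3. Step 7. What may go wrong: regiochemical leakage, methanol attacking the epoxide carbon nearer C1 through the chair with the ester arm axial, or acyl migration under the acid. Fallback (internal oxygen delivery, then O-methylation): it sets out from 7 and comes back at 9, which is ketalized to 10 as in the second half of step 7. Deprotonation with n-BuLi and acylation with Boc2O (THF, −78 °C) gives tert-butyl (S)-1-[(4-methoxybenzoyloxy)methyl]cyclohex-3-en-1-yl carbonate F5. mCPBA (NaHCO3, CH2Cl2) should epoxidize the face anti to the axial carbonate to give [(1R,3S,6S)-3-(tert-butoxycarbonyloxy)-7-oxabicyclo[4.1.0]heptan-3-yl]methyl 4-methoxybenzoate F6. BF3·OEt2 (CH2Cl2, −40 °C) makes the carbonate carbonyl open the nearer epoxide carbon in a 6-exo mode with loss of isobutene, giving [(1S,5S,6S)-6-hydroxy-3-oxo-2,4-dioxabicyclo[3.3.1]nonan-1-yl]methyl 4-methoxybenzoate F7, in which the oxygen cis to the C1 oxygen and the trans hydroxyl are fixed without a regiochemical choice. MeOTf with 2,6-di-tert-butyl-4-methylpyridine methylates that hydroxyl to [(1S,5S,6S)-6-methoxy-3-oxo-2,4-dioxabicyclo[3.3.1]nonan-1-yl]methyl 4-methoxybenzoate F8. K2CO3 in MeOH at 0 °C should cleave the cyclic carbonate faster than the benzoate and give 9.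

Further compounds
F1 | step 5 | (R)-1-bromocyclohex-3-ene-1-carbaldehyde | O=C[C@@]1(Br)CCC=CC1
F2 | step 5 | [(R)-1-bromocyclohex-3-en-1-yl]methanol | OC[C@@]1(Br)CCC=CC1
F3 | step 5 | (S)-1-oxaspiro[2.5]oct-5-ene | C1[C@]2(O1)CCC=CC2
F4 | step 17 | 3-[3-[(1S,2R)-1,3-dihydroxy-1-[(1S,5S,6S)-6-methoxy-3,3-dimethyl-2,4-dioxabicyclo[3.3.1]nonan-1-yl]propan-2-yl]-5-methoxy-4-(4,4,5,5-tetramethyl-1,3,2-dioxaborolan-2-yl)phenyl]propan-1-ol | OCCCc1cc([C@H](CO)[C@H](O)[C@]2(OC3(C)C)CC[C@H](OC)[C@@H](O3)C2)c(B4OC(C)(C)C(C)(C)O4)c(OC)c1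
F5 | step 7 | tert-butyl (S)-1-[(4-methoxybenzoyloxy)methyl]cyclohex-3-en-1-yl carbonate | COc1ccc(cc1)C(=O)OC[C@]1(OC(=O)OC(C)(C)C)CCC=CC1
F6 | step 7 | [(1R,3S,6S)-3-(tert-butoxycarbonyloxy)-7-oxabicyclo[4.1.0]heptan-3-yl]methyl 4-methoxybenzoate | COc1ccc(cc1)C(=O)OC[C@]1(OC(=O)OC(C)(C)C)CC[C@@H]2O[C@@H]2C1
F7 | step 7 | [(1S,5S,6S)-6-hydroxy-3-oxo-2,4-dioxabicyclo[3.3.1]nonan-1-yl]methyl 4-methoxybenzoate | COc1ccc(cc1)C(=O)OC[C@]1(OC2=O)CC[C@H](O)[C@@H](O2)C1
F8 | step 7 | [(1S,5S,6S)-6-methoxy-3-oxo-2,4-dioxabicyclo[3.3.1]nonan-1-yl]methyl 4-methoxybenzoate | COc1ccc(cc1)C(=O)OC[C@]1(OC2=O)CC[C@H](OC)[C@@H](O2)C1
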